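(The data stem from a simulated flask with constants of no real substance; scatter was added.)

At one charge of J the share of E turned into Z keeps its course when E is halved: winter and summer, both at 225 mM of J, stand at 25.6% and 25.7% of their E at 170 s.

| flask | E | J | time |
|---|---|---|---|
| winter | 150 mM | 225 mM |  |
| noon | 60.0 mM | 135 mM |  |
| dawn | 150 mM | 450 mM |  |
| summer | 75.0 mM | 225 mM |  |
| midnight | 60.0 mM | 90.0 mM | 170 s |

| winter run: time / s | winter run: [Z] / mM | noon run: time / s | noon run: [Z] / mM | dawn run: time / s | dawn run: [Z] / mM | summer run: time / s | summer run: [Z] / mM |
|---|---|---|---|---|---|---|---|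
| 34 | 16.5 | 34 | 6.5 | 34 | 20.3 | 34 | 8.7 |
| 68 | 26.5 | 68 | 9.7 | 68 | 30.1 | 68 | 14.5 |
| 100 | 33.0 | 100 | 11.9 | 100 | 34.7 | 100 | 17.2 |
| 140 | 37.3 | 140 | 13.9 | 140 | 36.1 | 140 | 19.0 |
| 170 | 38.4 | 170 | 15.4 | 170 | 34.4 | 170 | 19.3 |

(standard deviation of a reading: 0.4 mM)

- the power of [J] that the first rate follows, about the charge of the winter run; measure it at two percent of E made into Z
- the power of [E] that the first rate follows, about the charge of the winter run; measure it at two percent of E made into Z (one fixed amount of Z, the same in the runs compared)
- Z in the midnight run at 170 s, as a share of the E charged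

- Overall: E + J -> Z.
- Constant volume, constant temperature.
- Readings of a species count what is bound in complexes too.
- "The second partner" is J.
- An order is taken over about fifteen percent of the charge, up and down.

The decision is whether midnight, with J cut to 90.0 mM on 60.0 mM of E, should stand for the full 170 s or be stopped sooner, and that hangs on how near Z will then be to its ceiling. We describe each curve as a steady feed a against a drain proportional to Z, d[Z]/dt = a − λ[Z], which integrates to [Z] = (a/λ)(1 − exp(−λt)). Two readings at equal steps then give the ceiling a/λ and λ, the closing constant (a pseudo-first-order relaxation constant), which says how fast a flask closes on its ceiling.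

The winter readings at 34 s and 68 s give 0.0147 s⁻¹ and a ceiling of 41.9 mM. The curve so drawn reaches 38.5 mM at 170 s, where 38.4 mM was read. The same two readings of the dawn run, with more J, give a larger constant than winter's, 0.0214 s⁻¹, and a formal ceiling of 39.2 mM. This is no ceiling of the dawn flask, whose Z was read falling from 36.1 mM at 140 s to 34.4 mM at 170 s, so we use the two figures for the early part of its curve and no further.

A straight line in [J] through these two constants gives midnight 0.0107 s⁻¹. Midnight should therefore stand at 77.6% of its ceiling at 140 s and 83.8% at 170 s, so we leave it the full time. The feeds of winter and dawn give a power of J of 0.446, and the first readings of winter and summer give a power of E of 0.923. Scaling the noon feed 0.213 mM s⁻¹ down to midnight's J, we commit to 23.2% of the E charged.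

The forecast gives 0.45 for the power of J (range 0.2 to 0.8), 0.95 for the power of E (0.75 to 1.15), and 23% for midnight (20% to 26%), on this ground: “Midnight has less J than noon, so it forms Z more slowly but loses less.”

The midnight run gives 20.9% of its E as Z at 170 s. About the winter charge the first rate follows J to the power 0.60, which is 1.34 times the forecast's value, and E to the power 0.86.

    E + J ⇌ Z (0.05570 L mol⁻¹ s⁻¹, 0.004880 s⁻¹)
    Z + J → G (0.02620 L mol⁻¹ s⁻¹)
    E + J ⇌ EJ, settled at all times (7.050 L mol⁻¹)

The fast association of E + J to EJ is the reason for the weak power of J: taken away, the apparent order in [J] about the winter charge rises from 0.60 to 1.0, and the midnight share at 170 s rises from 20.9% to 30.0%. In the summer run, which has the J of winter, 0.0147 s⁻¹ carries the 8.7 mM read at 34 s to 20.3 mM at 170 s, where 19.3 mM was read.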